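**Retrosynthetic overview**

1. The C18–O ester bond is cut last: labdane alcohol 24 + hydroxy acid 38. Acid 38 comes from 3-methylcyclohex-2-en-1-one by Pd-catalysed asymmetric allylation (ring CH), Cu-catalysed methyl conjugate addition (chain CH(CH3)) and radical hydration (tertiary carbinol).
2. Alcohol 24 comes from keto aldehyde 10: C9 side chain by B-alkyl Suzuki coupling on the C9 enol triflate, 9α-H and C8 oxygen by hydroboration, C8=C17 by Wittig, C13=C14 by Horner–Wadsworth–Emmons.
3. Key disconnection: ring A of 10 comes from a ring-enlarged epoxide 9 by a stereospecific epoxide-to-aldehyde 1,2-shift (ring contraction). 9 comes from ring-closing metathesis (7 to 8) and epoxidation; 7 from 2-methylcyclohex-2-en-1-one by asymmetric conjugate addition (C5) and enolate alkylation (C10).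
4. Enabling feature: C4 is a quaternary ring carbon carrying a methyl (C19) and a one-carbon oxygenated branch (C18). That C(CH3)(CH2O–) unit between C3 and C5 is what remains when the ring bond C3–C18 of a 4,18-epoxy seven-membered ring (C1, C2, C3, C18, C4, C5, C10) migrates to C4. The trans C5/C10 relationship is fixed on ring B beforehand, so no ring-fusion centre is made in the ring closure.
5. Ring order: ring B (bought as 1), then a temporary seven-membered ring (step 3), then ring A (step 5, last ring of the skeleton). The cyclohexane of the acid is bought as 25.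

Key step: step 5

Assumption: in the catalyst-controlled step 21 the ligand enantiomer named is taken to give the configuration drawn; if the sense of induction is opposite, the mirror-image ligand is used. In steps 1 and 16, also catalyst-controlled, whichever ligand enantiomer furnishes the drawn configuration is taken. Locants C1–C20 follow labdane numbering.

**Labdane part**

Step 1
Reactants: 1 2-methylcyclohex-2-en-1-one; 2 isopropenylmagnesium bromide
Product: 4 trimethyl{[(3S)-2-methyl-3-(prop-1-en-2-yl)cyclohex-1-en-1-yl]oxy}silane, via magnesium enolate 3 (not isolated)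
Conditions: Cu(OTf)2 (3 mol %), trans-4,5-diphenyl-1,3-bis(2,4,6-trimethylbenzyl)imidazolinium chloride (4 mol %, enantiomer chosen for the C5 configuration), Et2O, −30 °C; then Me3SiCl, −30 to 23 °C
Reagents that add atoms: chlorotrimethylsilane C[Si](C)(C)Cl
Why: Copper-catalysed asymmetric conjugate addition of a Grignard reagent to an α-substituted cyclic enone, in which the chiral carbene–copper complex selects the enone face and sets C5, and silylation of the enolate fixes its position between C9 and C10.

Step 2
Reactants: 4 silyl enol ether; 5 5-iodopent-1-ene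
Product: 7 (2S,3S)-2-methyl-2-(pent-4-en-1-yl)-3-(prop-1-en-2-yl)cyclohexan-1-one, via lithium enolate 6 (not isolated)
Conditions: MeLi, THF, 0 °C; then 5, DMPU, −40 to 23 °C
Reagents that add atoms: none
Why: Regiospecific enolate alkylation (enolate released from the silyl enol ether), with the iodide entering anti to the neighbouring isopropenyl group, so the C10 quaternary centre is set with the new chain trans to the C5 substituent (the future trans ring fusion).

Step 3
Reactants: 7 diene ketone
Product: 8 (1S,7S)-2,7-dimethylbicyclo[5.4.0]undec-2-en-8-one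
Conditions: second-generation Grubbs catalyst RuCl2(=CHPh)(H2IMes)(PCy3) (5 mol %), CH2Cl2, 40 °C
Reagents that add atoms: none
Why: Ring-closing metathesis of the 1,1-disubstituted and the monosubstituted alkene should give the trisubstituted cycloheptene C4(CH3)=C18H with loss of ethene; no stereocentre is formed.

Step 4
Reactants: 8 bicyclic enone
Product: 9 (1R,7S)-2,3-epoxy-2,7-dimethylbicyclo[5.4.0]undecan-8-one, oxirane on the face opposite the C7 methyl (4α,18-epoxide in labdane numbering)
Conditions: m-CPBA, NaHCO3, CH2Cl2, 0 °C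
Reagents that add atoms: 3-chloroperoxybenzoic acid OOC(=O)c1cccc(Cl)c1
Why: Prilezhaev epoxidation of the only alkene, expected from the α face because the axial C10 methyl shields the β face of the chair-like seven-membered ring; this sets the oxirane configuration at C4 and C18.

Step 5
Reactants: 9 epoxy ketone
Product: 10 (1R,4aS,8aS)-1,4a-dimethyl-5-oxodecahydronaphthalene-1-carbaldehyde
Conditions: MeAl(OAr)2 (Ar = 4-bromo-2,6-di-tert-butylphenyl; from Me3Al and ArOH; 2.2 equiv), CH2Cl2, −78 to −20 °C
Reagents that add atoms: none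
Why: The bulky aluminium Lewis acid binds the oxirane oxygen and ionises the tertiary C4–O bond while the ring bond C3–C18 shifts from C18 to C4, leaving C18 as the aldehyde (semipinacol/Meinwald rearrangement). The closest known reaction type is the organoaluminium-promoted rearrangement of trisubstituted epoxides to α-quaternary aldehydes, including ring contraction of 1-methylcycloalkene oxides. Ring A (C1–C2–C3–C4–C5–C10) is closed by this 1,2-alkyl shift, that is by contraction of the seven-membered ring with extrusion of C18. The new stereocentre C4 is controlled by the oxirane: C3 enters anti to the departing oxygen (inversion at C4), so the α-oxirane gives 4β-methyl/4α-formyl, while C5 and C10 are untouched and the trans fusion is inherited. The step needs C4–O rather than C18–O cleavage and alkyl rather than hydride migration; the tertiary C4 secures the first, and the bulky Lewis acid together with relief of seven-ring strain should favour the second. The C9 ketone only consumes an extra equivalent of Lewis acid.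

Step 6
Reactants: 10 keto aldehyde
Product: 11 (4aS,5R,8aS)-5-(hydroxymethyl)-5,8a-dimethyloctahydronaphthalen-1(2H)-one
Conditions: NaBH4 (0.3 equiv), MeOH–CH2Cl2, −78 °C
Reagents that add atoms: none
Why: Chemoselective borohydride reduction of the aldehyde at low temperature, the C9 ketone next to the quaternary C10 being much slower; no stereocentre is formed.

Step 7
Reactants: 11 keto alcohol
Product: 12 (4aS,5R,8aS)-5-{[(tert-butyldimethylsilyl)oxy]methyl}-5,8a-dimethyloctahydronaphthalen-1(2H)-one
Conditions: TBSCl, imidazole, DMF, 23 °C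
Reagents that add atoms: tert-butyldimethylsilyl chloride CC(C)(C)[Si](C)(C)Cl
Why: Standard silylation of the primary alcohol, which protects C18–OH through the base, borane and ylide steps.

Step 8
Reactants: 12 silyl ether ketone
Product: 14 (4aS,5R,8aS)-5-{[(tert-butyldimethylsilyl)oxy]methyl}-5,8a-dimethyl-3,4,4a,5,6,7,8,8a-octahydronaphthalen-1-yl trifluoromethanesulfonate, via potassium enolate 13 (not isolated)
Conditions: KHMDS, THF, −78 °C; then PhNTf2, −78 to 0 °C
Reagents that add atoms: N-phenylbis(trifluoromethanesulfonimide) O=S(=O)(N(c1ccccc1)S(=O)(=O)C(F)(F)F)C(F)(F)F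
Why: Enol triflate formation, in which enolisation can only go toward C8 because C10 is quaternary.

Step 9
Reactants: 14 enol triflate; 15 2-ethenyl-2-methyl-1,3-dioxolane
Product: 17 18-[(tert-butyldimethylsilyl)oxy]-14,15-dinorlabd-8-en-13-one ethylene ketal, via alkylborane 16 (not isolated)
Conditions: 15, 9-BBN, THF, 0 to 23 °C; then 14, PdCl2(dppf) (5 mol %), AsPh3, Cs2CO3, DMF–H2O, 50 °C
Reagents that add atoms: none
Why: B-alkyl Suzuki–Miyaura coupling, with anti-Markovnikov hydroboration of the vinyl dioxolane giving the primary alkylborane that palladium transfers to C9.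

Step 10
Reactants: 17 trisubstituted alkene
Product: 19 18-[(tert-butyldimethylsilyl)oxy]-8α-hydroxy-14,15-dinorlabdan-13-one ethylene ketal (9α-H), via alkylborane 18 (not isolated)
Conditions: BH3·THF, THF, 0 to 23 °C; then NaOH, H2O2, 0 °C
Reagents that add atoms: hydrogen peroxide OO
Why: Hydroboration–oxidation with syn addition from the α face (the β face is blocked by the C10 methyl) and boron at the less substituted C8, so C9 receives its α-hydrogen (equatorial side chain) and C8 an α-hydroxyl.

Step 11
Reactants: 19 secondary alcohol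
Product: 20 18-[(tert-butyldimethylsilyl)oxy]-14,15-dinorlabdane-8,13-dione 13-ethylene ketal
Conditions: Dess–Martin periodinane, NaHCO3, CH2Cl2, 23 °C
Reagents that add atoms: none
Why: Mild periodinane oxidation to the C8 ketone; C9 already has the thermodynamically preferred equatorial side chain, so it is not at risk.

Step 12
Reactants: 20 C8 ketone
Product: 21 18-[(tert-butyldimethylsilyl)oxy]-14,15-dinorlabd-8(17)-en-13-one ethylene ketal
Conditions: Ph3PCH3Br, KOt-Bu, toluene, 23 to 60 °C
Reagents that add atoms: methyltriphenylphosphonium bromide C[P+](c1ccccc1)(c1ccccc1)c1ccccc1.[Br-]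
Why: Wittig methylenation installs the exocyclic C8=C17 alkene; ketal and silyl ether are inert to the ylide.

Step 13
Reactants: 21 ketal silyl ether
Product: 22 18-hydroxy-14,15-dinorlabd-8(17)-en-13-one
Conditions: HCl (2 M aq.), THF–MeOH, 23 °C
Reagents that add atoms: water O
Why: Acid hydrolysis removes the dioxolane and the silyl ether in one operation under conditions mild enough for the exocyclic alkene.

Step 14
Reactants: 22 hydroxy methyl ketone; 23 trimethyl phosphonoacetate
Product: 24 methyl (13E)-18-hydroxylabda-8(17),13-dien-15-oate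
Conditions: NaH (2.5 equiv), THF, 0 to 50 °C
Reagents that add atoms: none
Why: Horner–Wadsworth–Emmons olefination of the methyl ketone, expected to favour the E enoate (minor Z isomer removed by chromatography); the free alcohol is carried as its alkoxide.

**Acid part**

Step 15
Reactants: 25 3-methylcyclohex-2-en-1-one; 26 allyl chloroformate
Product: 28 3,3-dimethylcyclohex-1-en-1-yl prop-2-en-1-yl carbonate, via lithium enolate 27 (not isolated)
Conditions: Me2CuLi (from CuI, MeLi), Et2O, 0 °C; then 26, THF, −78 to 0 °C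
Reagents that add atoms: lithium dimethylcuprate [Li+].C[Cu-]C
Why: Cuprate conjugate addition gives the regiodefined enolate next to the gem-dimethyl carbon, and O-acylation with the chloroformate traps it as the allyl enol carbonate.

Step 16
Reactants: 28 allyl enol carbonate
Product: 29 (2R)-3,3-dimethyl-2-(prop-2-en-1-yl)cyclohexan-1-one
Conditions: Pd2(dba)3 (2.5 mol %), trans-N,N'-(cyclohexane-1,2-diyl)bis[2-(diphenylphosphanyl)benzamide] (5.5 mol %) of the handedness that delivers (R)-29, 1,4-dioxane, 23 °C
Reagents that add atoms: none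
Why: Palladium-catalysed decarboxylative asymmetric allylic alkylation (Tsuji–Trost type); the chiral ligand controls the enolate face and sets the ring CH stereocentre without external base.

Step 17
Reactants: 29 allyl ketone
Product: 30 (2R)-1,1-dimethyl-3-methylidene-2-(prop-2-en-1-yl)cyclohexane
Conditions: Zn, CH2Br2, TiCl4, THF–CH2Cl2, 0 to 23 °C
Reagents that add atoms: dibromomethane BrCBr
Why: Takai–Lombardo methylenation is non-basic, so the epimerisable α-stereocentre should survive.

Step 18
Reactants: 30 diene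
Product: 32 3-[(1R)-2,2-dimethyl-6-methylidenecyclohexyl]propan-1-ol, via alkylborane 31 (not isolated)
Conditions: Sia2BH (from BH3·THF, 2-methylbut-2-ene), THF, 0 °C; then NaOH, H2O2
Reagents that add atoms: hydrogen peroxide OO
Why: Hydroboration–oxidation with the bulky disiamylborane, which should select the monosubstituted vinyl group over the hindered exocyclic 1,1-disubstituted alkene.

Step 19
Reactants: 32 primary alcohol
Product: 33 3-[(1R)-2,2-dimethyl-6-methylidenecyclohexyl]propanal
Conditions: Dess–Martin periodinane, NaHCO3, CH2Cl2, 23 °C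
Reagents that add atoms: none
Why: Periodinane oxidation to the aldehyde under neutral conditions.

Step 20
Reactants: 33 aldehyde; 34 methyl (triphenyl-λ5-phosphanylidene)acetate
Product: 35 methyl (2E)-5-[(1R)-2,2-dimethyl-6-methylidenecyclohexyl]pent-2-enoate
Conditions: CH2Cl2, 23 °C
Reagents that add atoms: none
Why: Wittig reaction with a stabilised ylide, which should give the E enoate.

Step 21
Reactants: 35 enoate
Product: 36 methyl (3S)-5-[(1R)-2,2-dimethyl-6-methylidenecyclohexyl]-3-methylpentanoate
Conditions: MeMgBr, CuI (2 mol %), (S)-Tol-BINAP (3 mol %), t-BuOMe, −20 °C; then aq. NH4Cl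
Reagents that add atoms: methylmagnesium bromide C[Mg]Br
Why: Copper-catalysed asymmetric conjugate addition of a methyl Grignard reagent to an E α,β-unsaturated ester; the chiral diphosphine–copper complex sets the chain CH(CH3) centre, remote from the ring centre.

Step 22
Reactants: 36 exocyclic alkene ester
Product: 37 methyl (3S)-5-[(1R,2R)-2-hydroxy-2,6,6-trimethylcyclohexyl]-3-methylpentanoate
Conditions: Mn(dpm)3 (10 mol %), PhSiH3, O2 (1 atm), i-PrOH–CH2Cl2, 0 to 23 °C
Reagents that add atoms: dioxygen O=O
Why: Mukaiyama hydration (hydrogen-atom transfer to the CH2 terminus, then oxygen capture of the tertiary radical); the syn-axial methyl of the gem-dimethyl group blocks axial approach, so the C–O bond should form equatorial, trans to the side chain.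

Step 23
Reactants: 37 hydroxy ester
Product: 38 (3S)-5-[(1R,2R)-2-hydroxy-2,6,6-trimethylcyclohexyl]-3-methylpentanoic acid
Conditions: LiOH·H2O, THF–H2O, 23 °C; then aq. HCl
Reagents that add atoms: lithium hydroxide [Li+].[OH-]
Why: Saponification of the methyl ester; no stereocentre is epimerisable.

**Coupling**

Step 24
Reactants: 24 labdane alcohol; 38 hydroxy acid
Product: 39 methyl (13E)-18-{[(3S)-5-((1R,2R)-2-hydroxy-2,6,6-trimethylcyclohexyl)-3-methylpentanoyl]oxy}labda-8(17),13-dien-15-oate (CNP0174687.1)
Conditions: EDC·HCl, DMAP, CH2Cl2, 0 to 23 °C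
Reagents that add atoms: none
Why: Steglich esterification of the primary neopentyl alcohol; the hindered tertiary alcohol of the acid should not compete.

**Compound list**

1 | 2-methylcyclohex-2-en-1-one | CC1=CCCCC1=O | starting material
2 | isopropenylmagnesium bromide | CC(=C)[Mg]Br | starting material
3 | bromomagnesium (3S)-2-methyl-3-(prop-1-en-2-yl)cyclohex-1-en-1-olate | Br[Mg]OC1=C(C)[C@H](C(C)=C)CCC1 | intermediate
4 | trimethyl{[(3S)-2-methyl-3-(prop-1-en-2-yl)cyclohex-1-en-1-yl]oxy}silane | C[Si](C)(C)OC1=C(C)[C@H](C(C)=C)CCC1 | intermediate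
5 | 5-iodopent-1-ene | C=CCCCI | starting material
6 | lithium (3S)-2-methyl-3-(prop-1-en-2-yl)cyclohex-1-en-1-olate | [Li]OC1=C(C)[C@H](C(C)=C)CCC1 | intermediate
7 | (2S,3S)-2-methyl-2-(pent-4-en-1-yl)-3-(prop-1-en-2-yl)cyclohexan-1-one | O=C1[C@@](C)(CCCC=C)[C@H](C(C)=C)CCC1 | intermediate
8 | (1S,7S)-2,7-dimethylbicyclo[5.4.0]undec-2-en-8-one (trans-fused) | O=C1CCC[C@H]2C(C)=CCCC[C@]12C | intermediate
9 | (1R,7S)-2,3-epoxy-2,7-dimethylbicyclo[5.4.0]undecan-8-one, oxirane anti to the C7 methyl | O=C1CCC[C@H]2[C@]3(C)O[C@@H]3CCC[C@]12C | intermediate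
10 | (1R,4aS,8aS)-1,4a-dimethyl-5-oxodecahydronaphthalene-1-carbaldehyde | O=C1CCC[C@H]2[C@](C)(C=O)CCC[C@]12C | intermediate
11 | (4aS,5R,8aS)-5-(hydroxymethyl)-5,8a-dimethyloctahydronaphthalen-1(2H)-one | O=C1CCC[C@H]2[C@](C)(CO)CCC[C@]12C | intermediate
12 | (4aS,5R,8aS)-5-{[(tert-butyldimethylsilyl)oxy]methyl}-5,8a-dimethyloctahydronaphthalen-1(2H)-one | O=C1CCC[C@H]2[C@](C)(CO[Si](C)(C)C(C)(C)C)CCC[C@]12C | intermediate
13 | potassium enolate of 12 (enolised toward C8) | [K]OC1=CCC[C@H]2[C@](C)(CO[Si](C)(C)C(C)(C)C)CCC[C@]12C | intermediate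
14 | (4aS,5R,8aS)-5-{[(tert-butyldimethylsilyl)oxy]methyl}-5,8a-dimethyl-3,4,4a,5,6,7,8,8a-octahydronaphthalen-1-yl trifluoromethanesulfonate | FC(F)(F)S(=O)(=O)OC1=CCC[C@H]2[C@](C)(CO[Si](C)(C)C(C)(C)C)CCC[C@]12C | intermediate
15 | 2-ethenyl-2-methyl-1,3-dioxolane | C=CC1(C)OCCO1 | starting material
16 | 9-[2-(2-methyl-1,3-dioxolan-2-yl)ethyl]-9-borabicyclo[3.3.1]nonane | CC1(CCB2C3CCCC2CCC3)OCCO1 | intermediate
17 | 18-[(tert-butyldimethylsilyl)oxy]-14,15-dinorlabd-8-en-13-one ethylene ketal (5α-H, 10β-CH3, 4β-CH3) | C1(CCC3(C)OCCO3)=CCC[C@H]2[C@](C)(CO[Si](C)(C)C(C)(C)C)CCC[C@]12C | intermediate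
18 | 8α-boryl adduct of 17 (9α-H) | B[C@@H]1CC[C@H]2[C@](C)(CO[Si](C)(C)C(C)(C)C)CCC[C@]2(C)[C@H]1CCC3(C)OCCO3 | intermediate
19 | 18-[(tert-butyldimethylsilyl)oxy]-8α-hydroxy-14,15-dinorlabdan-13-one ethylene ketal | O[C@@H]1CC[C@H]2[C@](C)(CO[Si](C)(C)C(C)(C)C)CCC[C@]2(C)[C@H]1CCC3(C)OCCO3 | intermediate
20 | 18-[(tert-butyldimethylsilyl)oxy]-14,15-dinorlabdane-8,13-dione 13-ethylene ketal | O=C1CC[C@H]2[C@](C)(CO[Si](C)(C)C(C)(C)C)CCC[C@]2(C)[C@H]1CCC3(C)OCCO3 | intermediate
21 | 18-[(tert-butyldimethylsilyl)oxy]-14,15-dinorlabd-8(17)-en-13-one ethylene ketal | C=C1CC[C@H]2[C@](C)(CO[Si](C)(C)C(C)(C)C)CCC[C@]2(C)[C@H]1CCC3(C)OCCO3 | intermediate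
22 | 18-hydroxy-14,15-dinorlabd-8(17)-en-13-one | C=C1CC[C@H]2[C@](C)(CO)CCC[C@]2(C)[C@H]1CCC(C)=O | intermediate
23 | trimethyl phosphonoacetate | COC(=O)CP(=O)(OC)OC | starting material
24 | methyl (13E)-18-hydroxylabda-8(17),13-dien-15-oate | C=C1CC[C@H]2[C@](C)(CO)CCC[C@]2(C)[C@H]1CC/C(C)=C/C(=O)OC | intermediate
25 | 3-methylcyclohex-2-en-1-one | CC1=CC(=O)CCC1 | starting material
26 | allyl chloroformate | C=CCOC(Cl)=O | starting material
27 | lithium 3,3-dimethylcyclohex-1-en-1-olate | [Li]OC1=CC(C)(C)CCC1 | intermediate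
28 | 3,3-dimethylcyclohex-1-en-1-yl prop-2-en-1-yl carbonate | C=CCOC(=O)OC1=CC(C)(C)CCC1 | intermediate
29 | (2R)-3,3-dimethyl-2-(prop-2-en-1-yl)cyclohexan-1-one | C=CC[C@@H]1C(C)(C)CCCC1=O | intermediate
30 | (2R)-1,1-dimethyl-3-methylidene-2-(prop-2-en-1-yl)cyclohexane | C=CC[C@@H]1C(C)(C)CCCC1=C | intermediate
31 | {3-[(1R)-2,2-dimethyl-6-methylidenecyclohexyl]propyl}bis(3-methylbutan-2-yl)borane | CC(C)C(C)B(CCC[C@@H]1C(C)(C)CCCC1=C)C(C)C(C)C | intermediate
32 | 3-[(1R)-2,2-dimethyl-6-methylidenecyclohexyl]propan-1-ol | OCCC[C@@H]1C(C)(C)CCCC1=C | intermediate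
33 | 3-[(1R)-2,2-dimethyl-6-methylidenecyclohexyl]propanal | O=CCC[C@@H]1C(C)(C)CCCC1=C | intermediate
34 | methyl (triphenyl-λ5-phosphanylidene)acetate | COC(=O)C=P(c1ccccc1)(c1ccccc1)c1ccccc1 | starting material
35 | methyl (2E)-5-[(1R)-2,2-dimethyl-6-methylidenecyclohexyl]pent-2-enoate | COC(=O)/C=C/CC[C@@H]1C(C)(C)CCCC1=C | intermediate
36 | methyl (3S)-5-[(1R)-2,2-dimethyl-6-methylidenecyclohexyl]-3-methylpentanoate | COC(=O)C[C@@H](C)CC[C@@H]1C(C)(C)CCCC1=C | intermediate
37 | methyl (3S)-5-[(1R,2R)-2-hydroxy-2,6,6-trimethylcyclohexyl]-3-methylpentanoate | COC(=O)C[C@@H](C)CC[C@@H]1C(C)(C)CCC[C@@]1(C)O | intermediate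
38 | (3S)-5-[(1R,2R)-2-hydroxy-2,6,6-trimethylcyclohexyl]-3-methylpentanoic acid | OC(=O)C[C@@H](C)CC[C@@H]1C(C)(C)CCC[C@@]1(C)O | intermediate
39 | CNP0174687.1 | C=C1CC[C@H]2[C@](C)(COC(=O)C[C@@H](C)CC[C@@H]3C(C)(C)CCC[C@@]3(C)O)CCC[C@]2(C)[C@H]1CC/C(C)=C/C(=O)OC | target

**Step count**

Total: 24 steps. Longest linear sequence: 15 steps (steps 1–14 and 24); the acid part (steps 15–23) joins at step 24.

**Three steps most likely to fail**

Step 5. Under the Lewis acid the hydrogen on C18 may migrate instead of the C3–C18 ring bond (giving the seven-membered ring ketone), or a free C4 cation may form and the anti stereospecificity at C4 be lost. The fallback sets out from 4 and returns at 11; it closes ring A by a 6-exo-tet ester-enolate cycloalkylation instead. Compound 4 is treated with MeLi and then 1-chloro-3-iodopropane to give (2S,3S)-2-(3-chloropropyl)-2-methyl-3-(prop-1-en-2-yl)cyclohexan-1-one F1. Ketalisation (ethylene glycol, TsOH) gives the ethylene ketal of F1, F2. Hydroboration of the isopropenyl group (9-BBN, then NaOH/H2O2) gives the primary alcohol F3 (both epimers at the new CH(CH3) centre serve). Buffered TEMPO/NaOCl/NaClO2 oxidation gives the carboxylic acid F4, and Me3SiCHN2 its methyl ester F5. KHMDS with NaI in THF–DMPU then forms the C3–C4 bond to give the ketal-protected trans-decalin methyl ester F6; allylic 1,3-strain in the enolate (C5–H eclipsing the enolate double bond) should place the ester equatorial (4α) and the methyl axial (4β). LiAlH4 gives the ketal-protected hydroxymethyl decalin F7, and aqueous HCl in THF releases the ketone to give 11.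

Step 1. The alkenyl Grignard reagent may add with low enantioselectivity or partly in 1,2-fashion to the α-substituted enone. The fallback sets out from 2 and returns at 4. Reagent 2 is added to the parent cyclohex-2-en-1-one, for which copper-catalysed asymmetric conjugate addition is best established (CuBr·SMe2 with a chiral ferrocenyl diphosphine), and the magnesium enolate is methylated in the same flask (MeI, DMPU) to give trans-(2S,3R)-2-methyl-3-(prop-1-en-2-yl)cyclohexan-1-one F8. Thermodynamic silylation (Me3SiCl, NaI, Et3N, MeCN) toward the more substituted side then gives 4.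

Step 22. Oxygen capture of the tertiary radical may occur from both faces and give the epimeric carbinol. The fallback sets out from 36 and returns at 38. m-CPBA should epoxidise the exocyclic alkene from the equatorial direction to give the spiro-epoxide ester F9. LiAlH4 opens the epoxide at CH2 and reduces the ester to give (3S)-5-[(1R,2R)-2-hydroxy-2,6,6-trimethylcyclohexyl]-3-methylpentan-1-ol F10. TEMPO/NaOCl/NaClO2 oxidises the primary alcohol to acid 38.

Further compounds

F1 | step 5 | (2S,3S)-2-(3-chloropropyl)-2-methyl-3-(prop-1-en-2-yl)cyclohexan-1-one | O=C1[C@@](C)(CCCCl)[C@H](C(C)=C)CCC1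
F2 | step 5 | ethylene ketal of F1, (6S,7S)-6-(3-chloropropyl)-6-methyl-7-(prop-1-en-2-yl)-1,4-dioxaspiro[4.5]decane | O1CCOC12[C@@](C)(CCCCl)[C@H](C(C)=C)CCC2
F3 | step 5 | 2-[(6S,7S)-6-(3-chloropropyl)-6-methyl-1,4-dioxaspiro[4.5]decan-7-yl]propan-1-ol (epimers at C2 of the propanol) | O1CCOC12[C@@](C)(CCCCl)[C@H](C(C)CO)CCC2
F4 | step 5 | 2-[(6S,7S)-6-(3-chloropropyl)-6-methyl-1,4-dioxaspiro[4.5]decan-7-yl]propanoic acid | O1CCOC12[C@@](C)(CCCCl)[C@H](C(C)C(=O)O)CCC2
F5 | step 5 | methyl 2-[(6S,7S)-6-(3-chloropropyl)-6-methyl-1,4-dioxaspiro[4.5]decan-7-yl]propanoate | O1CCOC12[C@@](C)(CCCCl)[C@H](C(C)C(=O)OC)CCC2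
F6 | step 5 | ethylene ketal of the methyl ester that corresponds to aldehyde 10 (4α-CO2CH3, 4β-CH3, trans fusion) | O1CCOC13CCC[C@H]2[C@](C)(C(=O)OC)CCC[C@]32C
F7 | step 5 | ethylene ketal of 11 | O1CCOC13CCC[C@H]2[C@](C)(CO)CCC[C@]32C
F8 | step 1 | (2S,3R)-2-methyl-3-(prop-1-en-2-yl)cyclohexan-1-one | O=C1[C@@H](C)[C@H](C(C)=C)CCC1
F9 | step 22 | spiro-epoxide of 36 (oxirane oxygen equatorial, trans to the side chain) | COC(=O)C[C@@H](C)CC[C@@H]1C(C)(C)CCC[C@]12CO2
F10 | step 22 | (3S)-5-[(1R,2R)-2-hydroxy-2,6,6-trimethylcyclohexyl]-3-methylpentan-1-ol | OCC[C@@H](C)CC[C@@H]1C(C)(C)CCC[C@@]1(C)O
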